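**Retrosynthetic overview**
1. Target 21 ⇐ 20 ⇐ 19: removal of one silyl and thirteen benzyl groups from the fully protected trimer 19.
2. 19 ⇐ phenol 15 + epoxy aldehyde 14 + dimer 9 in one flask: the C4a–C4 bond (ortho-hydroxyalkylation) and the O1–C2 bond (6-endo epoxide opening) close ring C of the top unit, then the C4 carbinol ionises and C8 of the middle unit of 9 forms the interflavan bond.
3. Enabling feature: ring A of the top unit is a phloroglucinol ring, so C4a and the oxygen O1 on the adjacent C8a are a 1,3-C,O-dinucleophile; C4–C3–C2 of ring C maps onto a trans-2,3-epoxy aldehyde (C4 = CHO, C2 = benzylic epoxide carbon next to ring B); the O1/O5/O7 pattern of ring A also makes C4 ionisable for the C4–C8 bond.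
4. 9 ⇐ 8-lithio-penta-O-benzyl-ent-catechin + protected (+)-taxifolin, then ionic hydrogenation of the carbinol (3,4-cis 4β→8 bond); 14 ⇐ Sharpless epoxidation of a cinnamyl alcohol.
5. Ring order: the rings of the bottom and middle units are bought with (−)-catechin and (+)-taxifolin; the only ring built is ring C of the top unit (step 10); no ring is formed afterwards.

Key step: step 10

Remark: the target is read as gallocatechin-(4α→8)-catechin-(4β→8)-ent-catechin (top unit 2R,3S,4S, 3,4-trans interflavan bond; middle unit 2R,3S,4S, 3,4-cis interflavan bond; bottom unit 2S,3R). Compounds 1, 4, 10 and 15 are taken as commercial. C4 of 17 and 18 is an epimer mixture that converges on ionisation; 8 is drawn as its expected main epimer and either epimer converges likewise.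

**Step 1**
Reactants: 1 (−)-catechin
Product: 2 (2S,3R)-3,5,7-tris(benzyloxy)-2-[3,4-bis(benzyloxy)phenyl]chromane (penta-O-benzyl-ent-catechin)
Conditions: BnBr (6 equiv), NaH (5.5 equiv), DMF, −20 °C → rt
Reagents that add atoms: benzyl bromide, BrCc1ccccc1
Why: Williamson etherification of the four phenols and the secondary alcohol should give the pentaether without touching C2 or C3.

**Step 2**
Reactants: 2 penta-O-benzyl-ent-catechin
Product: 3 (2S,3R)-8-bromo-3,5,7-tris(benzyloxy)-2-[3,4-bis(benzyloxy)phenyl]chromane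
Conditions: NBS (1.0 equiv), CH2Cl2, −78 °C → rt
Reagents that add atoms: N-bromosuccinimide, O=C1CCC(=O)N1Br
Why: electrophilic aromatic bromination of the 5,7-dialkoxy ring A of O-benzylated flavans is known to occur at C8 in preference to C6.

**Step 3**
Reactants: 4 (+)-taxifolin
Product: 5 (2R,3R)-5,7-bis(benzyloxy)-2-[3,4-bis(benzyloxy)phenyl]-3-hydroxychroman-4-one
Conditions: BnBr (4.5 equiv), K2CO3, DMF, rt, N2, dark
Reagents that add atoms: benzyl bromide, BrCc1ccccc1
Why: Williamson etherification with the mild base K2CO3 should benzylate the four phenols (the chelated 5-OH last) and leave the α-hydroxy ketone and the 2,3-trans stereocentres intact.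

**Step 4**
Reactants: 5 tetra-O-benzyltaxifolin
Product: 6 (2R,3R)-5,7-bis(benzyloxy)-2-[3,4-bis(benzyloxy)phenyl]-3-(tert-butyldimethylsilyloxy)chroman-4-one
Conditions: TBSOTf, 2,6-lutidine, CH2Cl2, 0 °C
Reagents that add atoms: tert-butyldimethylsilyl triflate, CC(C)(C)[Si](C)(C)OS(=O)(=O)C(F)(F)F
Why: silylation of the secondary 3-hydroxyl with a silyl triflate and a hindered base should proceed without enolisation and places a bulky group on the β-face next to C4.

**Step 5**
Reactants: 3 8-bromo-penta-O-benzyl-ent-catechin; 6 silylated flavan-4-one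
Product: 9 3-O-TBS-5,7,3',4'-tetra-O-benzylcatechin-(4β→8)-3,5,7,3',4'-penta-O-benzyl-ent-catechin (upper unit 2,3-trans-3,4-cis), via aryllithium 7 (not isolated), via tertiary carbinol 8 (not isolated)
Conditions: 3, t-BuLi (2.0 equiv), THF, −78 °C; 6, −78 → −40 °C; then CF3CO2H (excess), n-Bu3SnH (3 equiv), CH2Cl2, −78 → 0 °C
Reagents that add atoms: none
Why: bromine–lithium exchange gives aryllithium 7, which adds to the C4 ketone of 6 (1,2-addition), and acid then ionises the doubly benzylic carbinol 8 to a cation that the tin hydride reduces (ionic hydrogenation) from the α-face, anti to the neighbouring 3-silyloxy group, so that the aryl group ends 4β and C4 of the middle unit is set 3,4-cis, a mode of delivery that has precedent in the 2,3-cis flavan-4-one series.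

**Step 6**
Reactants: 10 3,4,5-tris(benzyloxy)benzaldehyde
Product: 11 ethyl (E)-3-[3,4,5-tris(benzyloxy)phenyl]prop-2-enoate
Conditions: Ph3P=CHCO2Et, toluene, 90 °C
Reagents that add atoms: ethyl (triphenylphosphoranylidene)acetate, CCOC(=O)C=P(c1ccccc1)(c1ccccc1)c1ccccc1
Why: Wittig olefination with a stabilised ylide should give the (E)-cinnamate selectively.

**Step 7**
Reactants: 11 ethyl cinnamate
Product: 12 (E)-3-[3,4,5-tris(benzyloxy)phenyl]prop-2-en-1-ol
Conditions: i-Bu2AlH (2.2 equiv), CH2Cl2, −78 °C; then H2O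
Reagents that add atoms: none
Why: 1,2-reduction of the ester by i-Bu2AlH at low temperature should give the allylic alcohol without touching the alkene or the benzyl ethers.

**Step 8**
Reactants: 12 cinnamyl alcohol
Product: 13 [(2S,3S)-3-(3,4,5-tris(benzyloxy)phenyl)oxiran-2-yl]methanol
Conditions: Ti(OiPr)4 (10 mol %), L-(+)-diethyl tartrate (12 mol %), t-BuOOH (2 equiv), 4 Å molecular sieves, CH2Cl2, −20 °C
Reagents that add atoms: tert-butyl hydroperoxide, CC(C)(C)OO
Why: Sharpless asymmetric epoxidation of the (E)-allylic alcohol with L-(+)-diethyl tartrate delivers oxygen to the face that gives the (2S,3S)-epoxy alcohol and so sets both epoxide stereocentres.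

**Step 9**
Reactants: 13 epoxy alcohol
Product: 14 (2R,3S)-3-[3,4,5-tris(benzyloxy)phenyl]oxirane-2-carbaldehyde
Conditions: TEMPO (10 mol %), PhI(OAc)2 (1.1 equiv), CH2Cl2, rt
Reagents that add atoms: none
Why: the nitroxyl-catalysed oxidation converts the primary alcohol into the aldehyde under nearly neutral conditions, so the epoxide and the α-stereocentre should survive (the C2 descriptor becomes R only because the substituent priorities change).

**Step 10**
Reactants: 15 3,5-bis(benzyloxy)phenol; 14 epoxy aldehyde; 9 protected dimer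
Product: 19 5,7,3',4',5'-penta-O-benzylgallocatechin-(4α→8)-[3-O-TBS-5,7,3',4'-tetra-O-benzylcatechin]-(4β→8)-3,5,7,3',4'-penta-O-benzyl-ent-catechin, via titanium aryloxide 16 (not isolated), via epoxy carbinol 17 (not isolated), via flavan-3,4-diol 18 (not isolated)
Conditions: 15, Ti(OiPr)4 (1.05 equiv), toluene, rt, then removal of i-PrOH in vacuo; 14 (1.0 equiv), CH2Cl2, −40 → 0 °C, then rt; then 9 (1.5 equiv), TiCl4 (3 equiv), CH2Cl2, −78 → −30 °C; H2O
Reagents that add atoms: none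
Why: Proposed new method: titanium aryloxide 16 delivers the aldehyde of 14 to its ortho carbon through a six-membered chelate (C4a–C4 bond; closest known type: ortho-specific hydroxyalkylation of metal phenoxides by aldehydes), and the titanium-bound 2,3-epoxy alkoxide 17 is then opened at its distal, benzylic carbon by the phenoxide oxygen (O1–C2 bond; closest known types: Ti(OiPr)4-mediated C3-selective opening of 2,3-epoxy alcohols and the 6-endo phenol–epoxide closure used for flavan-3-ols). Ring C of the top unit thus closes in a 6-endo-tet mode, favoured over 5-exo by chelation of the epoxy alkoxide on tetravalent titanium and by benzylic stabilisation from ring B. C2 is set by inversion at the (3S) epoxide carbon and becomes 2R, C3 is the untouched (2R) epoxide carbon and becomes 3S (2,3-trans), and the configuration of the C4 carbinol is irrelevant because TiCl4 then ionises it to a cation stabilised by O1, O5 and O7 of ring A (closest known type: TiCl4-mediated condensation of benzylated flavan-3,4-diols with flavan nucleophiles). C8 of the middle unit of 9 should attack this cation anti to the titanium-bound C3 oxygen, which sets C4 as 4α (3,4-trans, all-equatorial) and forms the interflavan bond. The step needs ortho-C over para-C or O-alkylation of 15 (secured by the titanium chelate; the two ortho positions are equivalent), 6-endo over 5-exo opening (secured as above) and C8 over C6 attack by 9 (secured by the higher nucleophilicity of C8 in 5,7-di-O-benzylflavans and the blocked C8 of the bottom unit).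

**Step 11**
Reactants: 19 protected trimer
Product: 20 5,7,3',4',5'-penta-O-benzylgallocatechin-(4α→8)-5,7,3',4'-tetra-O-benzylcatechin-(4β→8)-3,5,7,3',4'-penta-O-benzyl-ent-catechin (free 3-OH on the top and middle units)
Conditions: n-Bu4NF (3 equiv), THF, rt → 40 °C
Reagents that add atoms: none
Why: fluoride cleaves the Si–O bond of the secondary silyl ether while benzyl ethers and interflavan bonds are inert.

**Step 12**
Reactants: 20 tridecabenzyl trimer
Product: 21 target, gallocatechin-(4α→8)-catechin-(4β→8)-ent-catechin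
Conditions: H2 (1 atm), Pd(OH)2/C, THF/MeOH/H2O, rt
Reagents that add atoms: none
Why: hydrogenolysis over Pd(OH)2/C cleaves all thirteen benzyl ethers, the standard last step for procyanidin benzyl ethers, and leaves the interflavan bonds and all stereocentres untouched.

**Compound list**
1 | (−)-catechin, (2S,3R)-2-(3,4-dihydroxyphenyl)chromane-3,5,7-triol | Oc1cc(O)c2c(c1)O[C@@H](c1ccc(O)c(O)c1)[C@H](O)C2 | starting material
2 | (2S,3R)-3,5,7-tris(benzyloxy)-2-[3,4-bis(benzyloxy)phenyl]chromane | c1c(OCc3ccccc3)cc(OCc3ccccc3)c2c1O[C@@H](c1ccc(OCc3ccccc3)c(OCc3ccccc3)c1)[C@H](OCc3ccccc3)C2 | intermediate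
3 | (2S,3R)-8-bromo-3,5,7-tris(benzyloxy)-2-[3,4-bis(benzyloxy)phenyl]chromane | Brc1c(OCc3ccccc3)cc(OCc3ccccc3)c2c1O[C@@H](c1ccc(OCc3ccccc3)c(OCc3ccccc3)c1)[C@H](OCc3ccccc3)C2 | intermediate
4 | (+)-taxifolin, (2R,3R)-2-(3,4-dihydroxyphenyl)-3,5,7-trihydroxychroman-4-one | Oc1cc(O)c2c(c1)O[C@H](c1ccc(O)c(O)c1)[C@@H](O)C2=O | starting material
5 | (2R,3R)-5,7-bis(benzyloxy)-2-[3,4-bis(benzyloxy)phenyl]-3-hydroxychroman-4-one | C(c3ccccc3)Oc1cc(OCc3ccccc3)c2c(c1)O[C@H](c1ccc(OCc3ccccc3)c(OCc3ccccc3)c1)[C@@H](O)C2=O | intermediate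
6 | (2R,3R)-5,7-bis(benzyloxy)-2-[3,4-bis(benzyloxy)phenyl]-3-(tert-butyldimethylsilyloxy)chroman-4-one | C(c3ccccc3)Oc1cc(OCc3ccccc3)c2c(c1)O[C@H](c1ccc(OCc3ccccc3)c(OCc3ccccc3)c1)[C@@H](O[Si](C)(C)C(C)(C)C)C2=O | intermediate
7 | 8-lithio derivative of 2 (aryllithium) | [Li]c1c(OCc3ccccc3)cc(OCc3ccccc3)c2c1O[C@@H](c1ccc(OCc3ccccc3)c(OCc3ccccc3)c1)[C@H](OCc3ccccc3)C2 | intermediate (not isolated)
8 | tertiary carbinol from 7 and 6: 4-hydroxy-4-(flavan-8-yl) adduct, expected mainly 4α-aryl-4β-hydroxy, formed as its lithium alkoxide | C(c3ccccc3)Oc1cc(OCc3ccccc3)c2c(c1)O[C@H](c1ccc(OCc3ccccc3)c(OCc3ccccc3)c1)[C@@H](O[Si](C)(C)C(C)(C)C)[C@]2(O)c1c(OCc3ccccc3)cc(OCc3ccccc3)c2c1O[C@@H](c1ccc(OCc3ccccc3)c(OCc3ccccc3)c1)[C@H](OCc3ccccc3)C2 | intermediate (not isolated)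
9 | 3-O-TBS-5,7,3',4'-tetra-O-benzylcatechin-(4β→8)-3,5,7,3',4'-penta-O-benzyl-ent-catechin | C(c3ccccc3)Oc1cc(OCc3ccccc3)c2c(c1)O[C@H](c1ccc(OCc3ccccc3)c(OCc3ccccc3)c1)[C@@H](O[Si](C)(C)C(C)(C)C)[C@H]2c1c(OCc3ccccc3)cc(OCc3ccccc3)c2c1O[C@@H](c1ccc(OCc3ccccc3)c(OCc3ccccc3)c1)[C@H](OCc3ccccc3)C2 | intermediate
10 | 3,4,5-tris(benzyloxy)benzaldehyde | O=Cc1cc(OCc3ccccc3)c(OCc3ccccc3)c(OCc3ccccc3)c1 | starting material
11 | ethyl (E)-3-[3,4,5-tris(benzyloxy)phenyl]prop-2-enoate | CCOC(=O)/C=C/c1cc(OCc3ccccc3)c(OCc3ccccc3)c(OCc3ccccc3)c1 | intermediate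
12 | (E)-3-[3,4,5-tris(benzyloxy)phenyl]prop-2-en-1-ol | OC/C=C/c1cc(OCc3ccccc3)c(OCc3ccccc3)c(OCc3ccccc3)c1 | intermediate
13 | [(2S,3S)-3-(3,4,5-tris(benzyloxy)phenyl)oxiran-2-yl]methanol | OC[C@@H]1O[C@H]1c1cc(OCc3ccccc3)c(OCc3ccccc3)c(OCc3ccccc3)c1 | intermediate
14 | (2R,3S)-3-[3,4,5-tris(benzyloxy)phenyl]oxirane-2-carbaldehyde | O=C[C@@H]1O[C@H]1c1cc(OCc3ccccc3)c(OCc3ccccc3)c(OCc3ccccc3)c1 | intermediate
15 | 3,5-bis(benzyloxy)phenol | Oc1cc(OCc3ccccc3)cc(OCc3ccccc3)c1 | starting material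
16 | [3,5-bis(benzyloxy)phenoxy]titanium triisopropoxide | CC(C)O[Ti](OC(C)C)(OC(C)C)Oc1cc(OCc3ccccc3)cc(OCc3ccccc3)c1 | intermediate (not isolated)
17 | 3,5-bis(benzyloxy)-2-{hydroxy[3-(3,4,5-tris(benzyloxy)phenyl)oxiran-2-yl]methyl}phenol, epoxide configuration as in 14, both carbinol epimers, titanium-bound | Oc1cc(OCc3ccccc3)cc(OCc3ccccc3)c1C(O)[C@@H]1O[C@H]1c1cc(OCc3ccccc3)c(OCc3ccccc3)c(OCc3ccccc3)c1 | intermediate (not isolated)
18 | (2R,3S)-5,7-bis(benzyloxy)-2-[3,4,5-tris(benzyloxy)phenyl]chromane-3,4-diol, C4 epimers, formed as its titanium diolate | C(c3ccccc3)Oc1cc(OCc3ccccc3)c2c(c1)O[C@H](c1cc(OCc3ccccc3)c(OCc3ccccc3)c(OCc3ccccc3)c1)[C@@H](O)C2O | intermediate (not isolated)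
19 | 5,7,3',4',5'-penta-O-benzylgallocatechin-(4α→8)-[3-O-TBS-5,7,3',4'-tetra-O-benzylcatechin]-(4β→8)-3,5,7,3',4'-penta-O-benzyl-ent-catechin | C(c3ccccc3)Oc1cc(OCc3ccccc3)c2c(c1)O[C@H](c1cc(OCc3ccccc3)c(OCc3ccccc3)c(OCc3ccccc3)c1)[C@@H](O)[C@@H]2c1c(OCc3ccccc3)cc(OCc3ccccc3)c2c1O[C@H](c1ccc(OCc3ccccc3)c(OCc3ccccc3)c1)[C@@H](O[Si](C)(C)C(C)(C)C)[C@H]2c1c(OCc3ccccc3)cc(OCc3ccccc3)c2c1O[C@@H](c1ccc(OCc3ccccc3)c(OCc3ccccc3)c1)[C@H](OCc3ccccc3)C2 | intermediate
20 | tridecabenzyl trimer with free 3-OH on the top and middle units | C(c3ccccc3)Oc1cc(OCc3ccccc3)c2c(c1)O[C@H](c1cc(OCc3ccccc3)c(OCc3ccccc3)c(OCc3ccccc3)c1)[C@@H](O)[C@@H]2c1c(OCc3ccccc3)cc(OCc3ccccc3)c2c1O[C@H](c1ccc(OCc3ccccc3)c(OCc3ccccc3)c1)[C@@H](O)[C@H]2c1c(OCc3ccccc3)cc(OCc3ccccc3)c2c1O[C@@H](c1ccc(OCc3ccccc3)c(OCc3ccccc3)c1)[C@H](OCc3ccccc3)C2 | intermediate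
21 | CNP0155646.2, gallocatechin-(4α→8)-catechin-(4β→8)-ent-catechin | Oc1cc(O)c2c(c1)O[C@H](c1cc(O)c(O)c(O)c1)[C@@H](O)[C@@H]2c1c(O)cc(O)c2c1O[C@H](c1ccc(O)c(O)c1)[C@@H](O)[C@H]2c1c(O)cc(O)c2c1O[C@@H](c1ccc(O)c(O)c1)[C@H](O)C2 | target

**Step count and risks**
Total steps: 12. Longest linear sequence: 7 steps (steps 6, 7, 8, 9, 10, 11, 12).

Step 10 (Proposed new method). What may go wrong: ionisation of the C4 carbinol before ring closure, self-condensation of the top unit through its own C8, or poor facial selectivity in the interflavan bond formation. Fallback, which sets out from dimer 9 and comes back at 19, with commercial (2R,3R)-dihydromyricetin as added material and known chemistry only: the dihydroflavonol is benzylated (BnBr, K2CO3, DMF) to its penta-O-benzyl ether F1, which NaBH4 in THF/EtOH reduces to the flavan-3,4-diol 18, now isolated. Acetylation (Ac2O, pyridine) gives the 3,4-diacetate F2. TMSOTf-catalysed condensation of F2 with 9 in CH2Cl2 at −78 °C, steered to the 3,4-trans product by the neighbouring 3-acetoxy group, gives the 3-O-acetyl trimer F3. Its acetate is removed with K2CO3 in MeOH/THF to give 19.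

Step 5. What may go wrong: enolisation or ring opening of ketone 6 by the basic aryllithium instead of addition, and poor facial selectivity of hydride delivery to the cation. Fallback, which sets out from 2 and comes back at 9, with commercial (−)-epicatechin as added material: the catechin is converted into its 5,7,3',4'-tetra-O-benzyl ether F4 (BnBr, K2CO3, DMF) and oxidised at C4 with DDQ in the presence of ethylene glycol to the 4β-(2-hydroxyethoxy) derivative F5. TiCl4-mediated condensation of F5 with 2 is attacked only from the β-face of the 2,3-cis electrophile, which fixes the 4β→8 bond in the epicatechin-(4β→8)-ent-catechin nonabenzyl ether F6. Dess–Martin oxidation of the 3-hydroxyl of the upper unit gives ketone F7. NaBH4/CeCl3 at −78 °C, approaching from the α-face away from the quasi-axial 4β-aryl group, should give the 2,3-trans-3,4-cis dimer alcohol F8, which TBSOTf/2,6-lutidine converts into 9. This detour needs neither an organolithium addition nor a hydride delivery to a cation.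

Step 11. What may go wrong: incomplete cleavage of the silyl ether, which is shielded between two flavan units in the trimer, and base-induced degradation when the reaction is forced. Fallback, which sets out from 9 and comes back at 20: the silyl ether is cleaved at the dimer stage, where it is far less shielded (HF·pyridine, THF), to give the dimer alcohol F9 (the same compound as F8), and step 10 is run with F9 in place of 9, which gives 20 directly.

**Further compounds**
F1 | step 10 | (2R,3R)-5,7-bis(benzyloxy)-3-hydroxy-2-[3,4,5-tris(benzyloxy)phenyl]chroman-4-one | C(c3ccccc3)Oc1cc(OCc3ccccc3)c2c(c1)O[C@H](c1cc(OCc3ccccc3)c(OCc3ccccc3)c(OCc3ccccc3)c1)[C@@H](O)C2=O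
F2 | step 10 | (2R,3R)-5,7-bis(benzyloxy)-2-[3,4,5-tris(benzyloxy)phenyl]chromane-3,4-diyl diacetate, C4 epimers | C(c3ccccc3)Oc1cc(OCc3ccccc3)c2c(c1)O[C@H](c1cc(OCc3ccccc3)c(OCc3ccccc3)c(OCc3ccccc3)c1)[C@@H](OC(C)=O)C2OC(C)=O
F3 | step 10 | 3-O-acetyl derivative of 19 (acetate on the top unit) | C(c3ccccc3)Oc1cc(OCc3ccccc3)c2c(c1)O[C@H](c1cc(OCc3ccccc3)c(OCc3ccccc3)c(OCc3ccccc3)c1)[C@@H](OC(C)=O)[C@@H]2c1c(OCc3ccccc3)cc(OCc3ccccc3)c2c1O[C@H](c1ccc(OCc3ccccc3)c(OCc3ccccc3)c1)[C@@H](O[Si](C)(C)C(C)(C)C)[C@H]2c1c(OCc3ccccc3)cc(OCc3ccccc3)c2c1O[C@@H](c1ccc(OCc3ccccc3)c(OCc3ccccc3)c1)[C@H](OCc3ccccc3)C2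
F4 | step 5 | 5,7,3',4'-tetra-O-benzyl-(−)-epicatechin (2R,3R) | C(c3ccccc3)Oc1cc(OCc3ccccc3)c2c(c1)O[C@H](c1ccc(OCc3ccccc3)c(OCc3ccccc3)c1)[C@H](O)C2
F5 | step 5 | 5,7,3',4'-tetra-O-benzyl-4β-(2-hydroxyethoxy)epicatechin | C(c3ccccc3)Oc1cc(OCc3ccccc3)c2c(c1)O[C@H](c1ccc(OCc3ccccc3)c(OCc3ccccc3)c1)[C@H](O)[C@H]2OCCO
F6 | step 5 | 5,7,3',4'-tetra-O-benzylepicatechin-(4β→8)-3,5,7,3',4'-penta-O-benzyl-ent-catechin | C(c3ccccc3)Oc1cc(OCc3ccccc3)c2c(c1)O[C@H](c1ccc(OCc3ccccc3)c(OCc3ccccc3)c1)[C@H](O)[C@H]2c1c(OCc3ccccc3)cc(OCc3ccccc3)c2c1O[C@@H](c1ccc(OCc3ccccc3)c(OCc3ccccc3)c1)[C@H](OCc3ccccc3)C2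
F7 | step 5 | 3-ketone of the upper unit of F6 | C(c3ccccc3)Oc1cc(OCc3ccccc3)c2c(c1)O[C@H](c1ccc(OCc3ccccc3)c(OCc3ccccc3)c1)C(=O)[C@H]2c1c(OCc3ccccc3)cc(OCc3ccccc3)c2c1O[C@@H](c1ccc(OCc3ccccc3)c(OCc3ccccc3)c1)[C@H](OCc3ccccc3)C2
F8 | step 5 | 5,7,3',4'-tetra-O-benzylcatechin-(4β→8)-3,5,7,3',4'-penta-O-benzyl-ent-catechin (free 3-OH on the upper unit) | C(c3ccccc3)Oc1cc(OCc3ccccc3)c2c(c1)O[C@H](c1ccc(OCc3ccccc3)c(OCc3ccccc3)c1)[C@@H](O)[C@H]2c1c(OCc3ccccc3)cc(OCc3ccccc3)c2c1O[C@@H](c1ccc(OCc3ccccc3)c(OCc3ccccc3)c1)[C@H](OCc3ccccc3)C2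
F9 | step 11 | dimer alcohol from desilylation of 9 (same structure as F8) | C(c3ccccc3)Oc1cc(OCc3ccccc3)c2c(c1)O[C@H](c1ccc(OCc3ccccc3)c(OCc3ccccc3)c1)[C@@H](O)[C@H]2c1c(OCc3ccccc3)cc(OCc3ccccc3)c2c1O[C@@H](c1ccc(OCc3ccccc3)c(OCc3ccccc3)c1)[C@H](OCc3ccccc3)C2
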